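(All runs are simulated from invented constants; scatter was added.)

A small charge of free catalyst, 0.54 mM in the flask, faces 20 mM of starting material, so finishing takes 37.0 rounds per catalyst.

| setting | theta | alpha | epsilon | flask |
|---|---|---|---|---|
| starting material | 20 mM (in portions, 3) | 20 mM (in portions, 3) | 40 mM (in portions, 3) | 20 mM (in portions, 3) |
| free catalyst | 0.36 mM | 0.81 mM | 0.54 mM | 0.54 mM |
| remark | run made earlier; portions every 5.0 min | run made earlier; portions every 5.0 min | run made earlier; portions every 5.0 min | the portions of starting material follow each other after 5.0 min, the first at the start |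
| time |  |  |  | 15 min |

| run | time / min | starting material / % | product / % | catalyst intermediate / % |
|---|---|---|---|---|
| theta | 2.50 | 26.2 | 5.1 | 0.9 |
| theta | 5.00 | 22.2 | 9.8 | 0.3 |
| theta | 6.00 | 52.9 | 10.5 | 1.3 |
| theta | 10.0 | 47.6 | 15.9 | 1.0 |
| alpha | 2.50 | 18.1 | 11.8 | 2.9 |
| alpha | 5.00 | 8.2 | 21.7 | 1.9 |
| alpha | 6.00 | 37.1 | 26.0 | 3.0 |
| alpha | 10.0 | 23.9 | 39.1 | 2.1 |
| epsilon | 0.667 | 30.2 | 1.2 | 1.2 |
| epsilon | 1.50 | 30.2 | 1.8 | 1.6 |
| epsilon | 4.00 | 25.9 | 6.5 | 0.4 |
| epsilon | 10.0 | 55.3 | 10.6 | 0 |

(readings scatter by 0.5 percentage points)

- a reading at the moment of an addition is taken just before it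
- percentages count the whole charge, also what has not yet gone in

- the species in which most of what was charged as starting material, at 15 min sits (catalyst intermediate / starting material / product)
- the largest share itself, whichever of these holds it, in percent of the starting material charged

We reckon with the turnover number, the product made per catalyst charged. Theta and alpha have the flask's charge of starting material, and at 5.00 min they stand at 5.44 and 5.36, then at 10.0 min at 8.83 and 9.65, although alpha carries 2.25 times the catalyst of theta. So in these two runs product follows the catalyst charged. The mean gain is 5.40 in the first stretch and 3.84 in the second, a ratio of 0.711. If that ratio holds, the third stretch adds 2.73, and the total of 12.0 is fewer rounds than the 37.0 needed. That makes product 32.3%. Just before the last portion, theta and alpha fall short of what had gone in by a mean 3.42% of the charge, which we keep as an allowance, so starting material comes to 64.3%.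

The weak link is the assumed ratio. After its last portion the flask should hold about 14.3 mM of starting material, and epsilon, with the flask's charge of free catalyst, read 10.4 mM at 4.00 min and 22.1 mM at 10.0 min, gaining 0.506 min⁻¹ in turnover number between those readings. Over the last stretch that gives 11.8, the turnover number of the flask, product per catalyst charged by 15 min, and starting material of 64.8%.

The forecast says starting material at 63%, 1.8 percentage points below our figure, on the ground that “the catalyst is being lost or parked, roughly in step with turnover”.

The flask gives starting material at 64.1%.

    starting material + free catalyst → catalyst intermediate (k = 2530 M⁻¹ min⁻¹)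
    catalyst intermediate → free catalyst + product (k = 1.40 min⁻¹)
    starting material + catalyst intermediate → spent catalyst A (k = 10.8 M⁻¹ min⁻¹)
    free catalyst → spent catalyst B (k = 0.0771 min⁻¹)

At 15 min spent catalyst A stands at 70.3% of the catalyst charged. Product of 31.5% is a turnover number of 11.7, against our 11.8. For a neighbouring flask charged with 1.4 mM of free catalyst, 11.8 gives 82.6% of product, and that flask holds 83.4%.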